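**Strategy**

The ring is numbered C1 (alkylidene carbon), C2 (CH with the 3-hydroxypropyl arm), C3 (quaternary carbon), C4 (carbinol carbon), C5, C6. Everything rests on cutting C1–C6 and C2–C3: a thermal intramolecular Diels–Alder reaction of a (Z)-dienyl (aS)-allenoate forms both bonds at once. The step exploits that the hydroxymethyl on C3 and the arm on C2 are cis (a hidden cis-fused γ-lactone tether), that the exocyclic tetrasubstituted C1=C enal is a hidden allene whose axis fixes C2, C3 and the alkene geometry, and that C4(CH3)OH is a hidden C4=C5 alkene. The precursor is an acyclic ester made from (S)-2-methylglycidol, CO and a dienol.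

Key step: step 7

Remark: (S)-2-methylglycidol is taken as the only source of absolute configuration; its S centre is relayed into the aS allene axis and from there into the ring.

**Route**

Step 1
Reactants: 1 but-2-yn-1-ol; 2 but-3-en-1-ylmagnesium bromide
Product: 4 (2Z)-2-(but-3-en-1-yl)-3-iodobut-2-en-1-ol, via cyclic alkenylmagnesium alkoxide 3 (not isolated)
Conditions: 2 (3.5 equiv), CuI (10 mol %), THF, 0 °C to reflux; then I2, −40 to 0 °C
Reagents that add atoms: iodine, II
Why: Copper-catalysed anti-carbomagnesiation of the propargylic alkoxide should place the butenyl group on C2 and magnesium on C3 inside a five-membered chelate, so iodinolysis with retention gives the tetrasubstituted iodide with I cis to CH2OH.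

Step 2
Reactants: 4 (2Z)-2-(but-3-en-1-yl)-3-iodobut-2-en-1-ol; 5 2-ethenyl-4,4,5,5-tetramethyl-1,3,2-dioxaborolane
Product: 6 (2Z)-2-(but-3-en-1-yl)-3-methylpenta-2,4-dien-1-ol
Conditions: Pd(PPh3)4 (5 mol %), K3PO4, 1,4-dioxane/H2O, 70 °C
Reagents that add atoms: none
Why: Suzuki–Miyaura coupling of the alkenyl iodide proceeds with retention of alkene geometry, so the vinyl group should end up cis to CH2OH (the Z diene).

Step 3
Reactants: 7 (S)-2-methylglycidol
Product: 8 (2R)-2-methyloxirane-2-carbaldehyde
Conditions: TEMPO (10 mol %), PhI(OAc)2, CH2Cl2, 0 °C to rt; carried on as a concentrated solution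
Reagents that add atoms: none
Why: Nitroxyl-catalysed oxidation of the primary alcohol stops at the aldehyde and cannot disturb the fully substituted epoxide stereocentre, which has no α-hydrogen.

Step 4
Reactants: 8 (2R)-2-methyloxirane-2-carbaldehyde
Product: 9 (2S)-2-ethynyl-2-methyloxirane
Conditions: dimethyl (1-diazo-2-oxopropyl)phosphonate, K2CO3, MeOH, 0 °C to rt; co-distilled into THF
Reagents that add atoms: dimethyl (1-diazo-2-oxopropyl)phosphonate, COP(=O)(OC)C(=[N+]=[N-])C(C)=O
Why: Ohira–Bestmann (Seyferth–Gilbert) homologation converts the non-enolisable aldehyde into the terminal alkyne under mild base without touching the stereocentre.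

Step 5
Reactants: 9 (2S)-2-ethynyl-2-methyloxirane; 6 (2Z)-2-(but-3-en-1-yl)-3-methylpenta-2,4-dien-1-ol
Product: 10 (2Z)-2-(but-3-en-1-yl)-3-methylpenta-2,4-dien-1-yl (aS)-5-hydroxy-4-methylpenta-2,3-dienoate
Conditions: 6 (2.5 equiv, excess recovered), Pd(PPh3)4 (5 mol %), CO (5 atm), THF, 40 °C
Reagents that add atoms: carbon monoxide, [C-]#[O+]
Why: Palladium-catalysed carbonylation of an alkynyl oxirane: zerovalent palladium opens the oxirane by anti SN2′ oxidative addition to an allenylpalladium alkoxide, CO insertion and alcoholysis by 6 give the 5-hydroxy-2,3-dienoate, and the anti pathway should transfer the S centre into the aS axis.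

Step 6
Reactants: 10 (2Z)-2-(but-3-en-1-yl)-3-methylpenta-2,4-dien-1-yl (aS)-5-hydroxy-4-methylpenta-2,3-dienoate
Product: 11 (2Z)-2-(but-3-en-1-yl)-3-methylpenta-2,4-dien-1-yl (aS)-4-methyl-5-[(triisopropylsilyl)oxy]penta-2,3-dienoate
Conditions: TIPSOTf, 2,6-lutidine, CH2Cl2, −78 °C
Reagents that add atoms: triisopropylsilyl trifluoromethanesulfonate, CC(C)[Si](C(C)C)(C(C)C)OS(=O)(=O)C(F)(F)F
Why: Silylation with a silyl triflate and a non-nucleophilic base protects the primary alcohol without conjugate addition to the allenoate and makes this γ-substituent much larger than the γ-methyl.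

Step 7
Reactants: 11 (2Z)-2-(but-3-en-1-yl)-3-methylpenta-2,4-dien-1-yl (aS)-4-methyl-5-[(triisopropylsilyl)oxy]penta-2,3-dienoate
Product: 12 (3aR,7aR,7Z)-3a-(but-3-en-1-yl)-4-methyl-7-{1-[(triisopropylsilyl)oxy]propan-2-ylidene}-3a,6,7,7a-tetrahydro-2-benzofuran-1(3H)-one
Conditions: toluene (0.005 M), BHT (10 mol %), 135 °C, sealed vessel
Reagents that add atoms: none
Why: A concerted thermal intramolecular [4+2] cycloaddition joins the diene termini to the ester-conjugated α,β-double bond of the allenoate; the closest known reaction type is the ester-tethered intramolecular Diels–Alder reaction of dienyl allenecarboxylates, with the axial-to-central chirality transfer known for γ-substituted allenoates. The cyclohexene is closed by suprafacial union of diene C1/C4 with allene Cα/Cβ, and the three-atom CH2–O–C(=O) tether makes this a type 1 cycloaddition in the fused mode, which closes the γ-lactone ring in the same event. Because the Z diene carries the tether on its inside position, only the cis-fused lactone is geometrically accessible, so the CH2O on the new quaternary carbon is cis to the carbonyl on the new CH. The diene should add to the α,β-π face that carries the γ-methyl and avoid the γ-CH2OTIPS, which fixes the exocyclic alkene (CH3 syn to the ring CH2, CH2OTIPS syn to the ring CH) and, through the aS axis, the absolute configuration of both ring stereocentres. Site selectivity for the α,β-bond is secured by conjugation with the ester and by the tether length (the other allene bond would need a six-membered lactone with two adjacent quaternary carbons), and high dilution suppresses bimolecular reaction. The selectivity the step needs most is facial, and it rests on the size difference between CH3 and CH2OTIPS; the minor face would give the separable E-alkene diastereomer.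

Step 8
Reactants: 12 the cis-fused lactone
Product: 13 (3aR,7aR,7Z)-3a-(but-3-en-1-yl)-4-methyl-7-{1-[(triisopropylsilyl)oxy]propan-2-ylidene}-1,3,3a,6,7,7a-hexahydro-2-benzofuran-1-ol (anomer mixture)
Conditions: i-Bu2AlH (1.1 equiv), CH2Cl2, −78 °C; aqueous potassium sodium tartrate
Reagents that add atoms: none
Why: Partial hydride reduction of a γ-lactone at low temperature stops at the stable five-membered lactol and leaves the silyl ether and alkenes untouched.

Step 9
Reactants: 13 the lactol; 14 ethyl (triphenylphosphoranylidene)acetate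
Product: 15 ethyl (2E)-3-[6-(but-3-en-1-yl)-6-(hydroxymethyl)-5-methyl-2-{(Z)-1-[(triisopropylsilyl)oxy]propan-2-ylidene}cyclohex-4-en-1-yl]prop-2-enoate (ring configuration as in 12, hydroxymethyl cis to the propenoate arm)
Conditions: toluene, 80 °C
Reagents that add atoms: none
Why: Wittig olefination of the open hydroxy-aldehyde tautomer with the stabilised ylide gives the E enoate and frees the neopentyl CH2OH under neutral conditions that should avoid epimerisation of the allylic CH and oxa-Michael closure.

Step 10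
Reactants: 15 the enoate
Product: 16 ethyl 3-[6-(but-3-en-1-yl)-6-(hydroxymethyl)-5-methyl-2-{(Z)-1-[(triisopropylsilyl)oxy]propan-2-ylidene}cyclohex-4-en-1-yl]propanoate
Conditions: Cu(OAc)2 (5 mol %), 1,2-bis(diphenylphosphino)benzene (5 mol %), (EtO)2MeSiH, t-BuOH, toluene, rt
Reagents that add atoms: none
Why: Copper hydride conjugate reduction is specific for the electron-poor enoate C=C and should leave the terminal, trisubstituted and tetrasubstituted alkenes alone.

Step 11
Reactants: 16 the saturated ester
Product: 17 the 4,5-epoxide of 16 (epoxide oxygen cis to CH2OH; ethyl 3-[…]propanoate with a 7-oxabicyclo[4.1.0]heptane core)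
Conditions: VO(acac)2 (5 mol %), t-BuOOH, CH2Cl2, 0 °C to rt
Reagents that add atoms: tert-butyl hydroperoxide, CC(C)(C)OO
Why: Vanadium-catalysed hydroxyl-directed epoxidation of the homoallylic alcohol delivers oxygen to the ring alkene from the face of the CH2OH group, which sets both epoxide carbons; the ester and the remote alkenes should not react.

Step 12
Reactants: 17 the epoxy alcohol; 18 methacrolein
Product: 19 the (E)-enal ethyl 3-[epoxy ring bearing a (3E)-4-methyl-5-oxopent-3-en-1-yl chain on the quaternary carbon]propanoate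
Conditions: second-generation Grubbs catalyst (5 mol %), 18 (10 equiv), CH2Cl2, 40 °C
Reagents that add atoms: none
Why: Olefin cross-metathesis of the monosubstituted butenyl alkene with excess methacrolein gives the thermodynamically favoured E trisubstituted enal, and the hindered tetrasubstituted alkene is inert to the ruthenium carbene.

Step 13
Reactants: 20 geranyl bromide; 21 triethyl phosphite
Product: 22 diethyl [(2E)-3,7-dimethylocta-2,6-dien-1-yl]phosphonate
Conditions: neat, 130 °C, bromoethane distilled off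
Reagents that add atoms: none
Why: Michaelis–Arbuzov reaction of the allylic bromide gives the allylic phosphonate with the E alkene retained.

Step 14
Reactants: 19 the enal; 22 diethyl geranylphosphonate
Product: 23 ethyl 3-[epoxy ring bearing the (3E,5E,7E)-4,8,12-trimethyltrideca-3,5,7,11-tetraen-1-yl chain]propanoate
Conditions: 22 (3 equiv), n-BuLi (3 equiv), THF, −78 °C; then 19, −78 °C to rt
Reagents that add atoms: none
Why: Horner–Wadsworth–Emmons olefination of the enal with the lithiated allylic phosphonate forms the central disubstituted alkene E-selectively and completes the E,E,E triene; the excess base covers the free hydroxyl, and the cis-disposed alkoxide cannot open the epoxide from its back side.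

Step 15
Reactants: 23 the triene epoxy ester
Product: 24 (2R,3S,4S)-triol with the C1 side arm still as the TIPS ether: 3-(hydroxymethyl)-2-(3-hydroxypropyl)-4-methyl-1-{(Z)-1-[(triisopropylsilyl)oxy]propan-2-ylidene}-3-[(3E,5E,7E)-4,8,12-trimethyltrideca-3,5,7,11-tetraen-1-yl]cyclohexan-4-ol
Conditions: LiAlH4, THF, 0 to 45 °C
Reagents that add atoms: none
Why: LiAlH4 reduces the ester to the primary alcohol and opens the trisubstituted epoxide by external hydride attack at the less substituted CH carbon, so the tertiary alcohol keeps its oxygen cis to CH2OH.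

Step 16
Reactants: 24 the silyl ether triol
Product: 25 (2R,3S,4S)-tetraol, (2Z)-2-[4-hydroxy-3-(hydroxymethyl)-2-(3-hydroxypropyl)-4-methyl-3-(trienyl chain)cyclohexylidene]propan-1-ol
Conditions: Bu4NF, THF, 0 °C to rt
Reagents that add atoms: none
Why: Fluoride cleaves the silyl ether and releases the allylic primary alcohol without affecting the triene.

Step 17
Reactants: 25 the tetraol
Product: 26 target, (2Z)-2-[(2R,3S,4S)-4-hydroxy-3-(hydroxymethyl)-2-(3-hydroxypropyl)-4-methyl-3-[(3E,5E,7E)-4,8,12-trimethyltrideca-3,5,7,11-tetraen-1-yl]cyclohexylidene]propanal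
Conditions: MnO2 (activated, excess), CH2Cl2, rt
Reagents that add atoms: none
Why: MnO2 oxidises only the allylic alcohol to the tetrasubstituted enal and should leave the two saturated primary alcohols and the tertiary alcohol untouched; the alkene geometry cannot change under these neutral conditions.

**Compound list**

1 | but-2-yn-1-ol | CC#CCO | starting material
2 | but-3-en-1-ylmagnesium bromide | C=CCC[Mg]Br | starting material
3 | 4-(but-3-en-1-yl)-3-methyl-2,5-dihydro-1,2-oxamagnesole (cyclic alkenylmagnesium alkoxide) | CC1=C(CCC=C)CO[Mg]1 | intermediate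
4 | (2Z)-2-(but-3-en-1-yl)-3-iodobut-2-en-1-ol | C/C(I)=C(/CO)CCC=C | intermediate
5 | 2-ethenyl-4,4,5,5-tetramethyl-1,3,2-dioxaborolane | C=CB1OC(C)(C)C(C)(C)O1 | starting material
6 | (2Z)-2-(but-3-en-1-yl)-3-methylpenta-2,4-dien-1-ol | C=C/C(C)=C(\CO)CCC=C | intermediate
7 | (S)-2-methylglycidol, [(2S)-2-methyloxiran-2-yl]methanol | C[C@]1(CO)CO1 | starting material
8 | (2R)-2-methyloxirane-2-carbaldehyde | C[C@]1(C=O)CO1 | intermediate
9 | (2S)-2-ethynyl-2-methyloxirane | C[C@]1(C#C)CO1 | intermediate
10 | (2Z)-2-(but-3-en-1-yl)-3-methylpenta-2,4-dien-1-yl (aS)-5-hydroxy-4-methylpenta-2,3-dienoate | C=C/C(C)=C(\COC(=O)C=[C@@]=C(C)CO)CCC=C | intermediate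
11 | (2Z)-2-(but-3-en-1-yl)-3-methylpenta-2,4-dien-1-yl (aS)-4-methyl-5-[(triisopropylsilyl)oxy]penta-2,3-dienoate | C=C/C(C)=C(\COC(=O)C=[C@@]=C(C)CO[Si](C(C)C)(C(C)C)C(C)C)CCC=C | intermediate
12 | (3aR,7aR,7Z)-3a-(but-3-en-1-yl)-4-methyl-7-{1-[(triisopropylsilyl)oxy]propan-2-ylidene}-3a,6,7,7a-tetrahydro-2-benzofuran-1(3H)-one (cis-fused) | C=CCC[C@@]12COC(=O)[C@@H]1/C(=C(/C)CO[Si](C(C)C)(C(C)C)C(C)C)CC=C2C | intermediate
13 | corresponding lactol, 1,3,3a,6,7,7a-hexahydro-2-benzofuran-1-ol (anomer mixture) | C=CCC[C@@]12COC(O)[C@@H]1/C(=C(/C)CO[Si](C(C)C)(C(C)C)C(C)C)CC=C2C | intermediate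
14 | ethyl (triphenylphosphoranylidene)acetate | CCOC(=O)C=P(c1ccccc1)(c1ccccc1)c1ccccc1 | starting material
15 | ethyl (2E)-3-[6-(but-3-en-1-yl)-6-(hydroxymethyl)-5-methyl-2-{(Z)-1-[(triisopropylsilyl)oxy]propan-2-ylidene}cyclohex-4-en-1-yl]prop-2-enoate | C=CCC[C@@]1(CO)[C@H](/C=C/C(=O)OCC)/C(=C(/C)CO[Si](C(C)C)(C(C)C)C(C)C)CC=C1C | intermediate
16 | ethyl 3-[6-(but-3-en-1-yl)-6-(hydroxymethyl)-5-methyl-2-{(Z)-1-[(triisopropylsilyl)oxy]propan-2-ylidene}cyclohex-4-en-1-yl]propanoate | C=CCC[C@@]1(CO)[C@H](CCC(=O)OCC)/C(=C(/C)CO[Si](C(C)C)(C(C)C)C(C)C)CC=C1C | intermediate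
17 | 4,5-epoxide of 16, epoxide oxygen cis to CH2OH | C=CCC[C@@]1(CO)[C@H](CCC(=O)OCC)/C(=C(/C)CO[Si](C(C)C)(C(C)C)C(C)C)C[C@@H]2O[C@]12C | intermediate
18 | methacrolein (2-methylprop-2-enal) | C=C(C)C=O | starting material
19 | epoxy ester bearing the (3E)-4-methyl-5-oxopent-3-en-1-yl chain | O=C/C(C)=C/CC[C@@]1(CO)[C@H](CCC(=O)OCC)/C(=C(/C)CO[Si](C(C)C)(C(C)C)C(C)C)C[C@@H]2O[C@]12C | intermediate
20 | geranyl bromide, (2E)-1-bromo-3,7-dimethylocta-2,6-diene | CC(C)=CCC/C(C)=C/CBr | starting material
21 | triethyl phosphite | CCOP(OCC)OCC | starting material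
22 | diethyl [(2E)-3,7-dimethylocta-2,6-dien-1-yl]phosphonate | CC(C)=CCC/C(C)=C/CP(=O)(OCC)OCC | intermediate
23 | epoxy ester bearing the (3E,5E,7E)-4,8,12-trimethyltrideca-3,5,7,11-tetraen-1-yl chain | CC(C)=CCC/C(C)=C/C=C/C(C)=C/CC[C@@]1(CO)[C@H](CCC(=O)OCC)/C(=C(/C)CO[Si](C(C)C)(C(C)C)C(C)C)C[C@@H]2O[C@]12C | intermediate
24 | (2R,3S,4S)-triol, C1 side arm as TIPS ether | CC(C)=CCC/C(C)=C/C=C/C(C)=C/CC[C@@]1(CO)[C@H](CCCO)/C(=C(/C)CO[Si](C(C)C)(C(C)C)C(C)C)CC[C@]1(C)O | intermediate
25 | (2R,3S,4S)-tetraol, (2Z)-2-[cyclohexylidene]propan-1-ol | CC(C)=CCC/C(C)=C/C=C/C(C)=C/CC[C@@]1(CO)[C@H](CCCO)/C(=C(/C)CO)CC[C@]1(C)O | intermediate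
26 | CNP0179699.2, (2Z)-2-[(2R,3S,4S)-4-hydroxy-3-(hydroxymethyl)-2-(3-hydroxypropyl)-4-methyl-3-[(3E,5E,7E)-4,8,12-trimethyltrideca-3,5,7,11-tetraen-1-yl]cyclohexylidene]propanal | CC(C)=CCC/C(C)=C/C=C/C(C)=C/CC[C@@]1(CO)[C@H](CCCO)/C(=C(/C)C=O)CC[C@]1(C)O | target

**Step count**

Total: 17 steps. Longest linear sequence: 14 steps (steps 1, 2, 5–12, 14–17 from but-2-yn-1-ol; the same length from 7 through steps 3 and 4).

**Steps most likely to fail**

Step 7. A [1,5]-hydrogen shift of the Z diene (from the tether CH2 to the diene terminus) or thermal isomerisation of the allenoate to a 2,4-dienoate may outrun the strained cycloaddition. The fallback changes the diene geometry, sets out from 9 and comes back at 12. Ethyl acetoacetate is alkylated with 4-bromobut-1-ene (NaOEt, EtOH) to ethyl 2-acetylhex-5-enoate F1. Tf2O with aqueous Me4NOH in hexane should give the E enol triflate, ethyl (2E)-2-(but-3-en-1-yl)-3-{[(trifluoromethyl)sulfonyl]oxy}but-2-enoate F2. Suzuki–Miyaura coupling with 5 gives ethyl (2E)-2-(but-3-en-1-yl)-3-methylpenta-2,4-dienoate F3, and i-Bu2AlH gives (2E)-2-(but-3-en-1-yl)-3-methylpenta-2,4-dien-1-ol F4. Carbonylative coupling with 9 as in step 5 gives the (2E)-dienyl (aS)-5-hydroxy-4-methylpenta-2,3-dienoate F5, and silylation as in step 6 gives its TIPS ether F6. With the tether on the outside position of the diene, cycloaddition should proceed near 100 °C; cis-fused 12 is then separated from any trans-fused isomer.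

Step 5. The acylpalladium intermediate may be captured by the hydroxyl of product already formed (oligoester formation), and zerovalent palladium may racemise the allenylpalladium species or ionise the dienyl ester. The fallback sets out from 9 and comes back at 11. Carbonylation of 9 in methanol (Pd(PPh3)4, CO) gives methyl (aS)-5-hydroxy-4-methylpenta-2,3-dienoate F7. TIPSOTf/2,6-lutidine gives methyl (aS)-4-methyl-5-[(triisopropylsilyl)oxy]penta-2,3-dienoate F8, and LiOH in THF/H2O at 0 °C gives (aS)-4-methyl-5-[(triisopropylsilyl)oxy]penta-2,3-dienoic acid F9. Esterification of F9 with 6 (2-chloro-1-methylpyridinium iodide, Et3N, CH2Cl2) gives 11, so the dienyl ester never meets palladium.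

Step 14. The ambident allylic phosphonate anion may add through its γ-carbon or give poor E/Z control at the new alkene, and the lithium alkoxide may slow the addition. The fallback is a Julia–Kocienski olefination; it sets out from 19 (with 20 as the source of the geranyl unit) and comes back at 23. Geranyl bromide 20 with 1-phenyl-1H-tetrazole-5-thiol and K2CO3 gives 5-{[(2E)-3,7-dimethylocta-2,6-dien-1-yl]sulfanyl}-1-phenyl-1H-tetrazole F10. Oxidation with (NH4)6Mo7O24/H2O2 gives 5-{[(2E)-3,7-dimethylocta-2,6-dien-1-yl]sulfonyl}-1-phenyl-1H-tetrazole F11. Its potassium anion (KN(SiMe3)2, 1,2-dimethoxyethane, −60 °C) is condensed with 19 to give 23.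

**Further compounds**

F1 | step 7 | ethyl 2-acetylhex-5-enoate | C=CCCC(C(C)=O)C(=O)OCC
F2 | step 7 | ethyl (2E)-2-(but-3-en-1-yl)-3-{[(trifluoromethyl)sulfonyl]oxy}but-2-enoate | C/C(OS(=O)(=O)C(F)(F)F)=C(/CCC=C)C(=O)OCC
F3 | step 7 | ethyl (2E)-2-(but-3-en-1-yl)-3-methylpenta-2,4-dienoate | C=C/C(C)=C(\CCC=C)C(=O)OCC
F4 | step 7 | (2E)-2-(but-3-en-1-yl)-3-methylpenta-2,4-dien-1-ol | C=C/C(C)=C(\CCC=C)CO
F5 | step 7 | (2E)-2-(but-3-en-1-yl)-3-methylpenta-2,4-dien-1-yl (aS)-5-hydroxy-4-methylpenta-2,3-dienoate | C=C/C(C)=C(\CCC=C)COC(=O)C=[C@@]=C(C)CO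
F6 | step 7 | (2E)-2-(but-3-en-1-yl)-3-methylpenta-2,4-dien-1-yl (aS)-4-methyl-5-[(triisopropylsilyl)oxy]penta-2,3-dienoate | C=C/C(C)=C(\CCC=C)COC(=O)C=[C@@]=C(C)CO[Si](C(C)C)(C(C)C)C(C)C
F7 | step 5 | methyl (aS)-5-hydroxy-4-methylpenta-2,3-dienoate | COC(=O)C=[C@@]=C(C)CO
F8 | step 5 | methyl (aS)-4-methyl-5-[(triisopropylsilyl)oxy]penta-2,3-dienoate | COC(=O)C=[C@@]=C(C)CO[Si](C(C)C)(C(C)C)C(C)C
F9 | step 5 | (aS)-4-methyl-5-[(triisopropylsilyl)oxy]penta-2,3-dienoic acid | OC(=O)C=[C@@]=C(C)CO[Si](C(C)C)(C(C)C)C(C)C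
F10 | step 14 | 5-{[(2E)-3,7-dimethylocta-2,6-dien-1-yl]sulfanyl}-1-phenyl-1H-tetrazole | CC(C)=CCC/C(C)=C/CSc1nnnn1-c1ccccc1
F11 | step 14 | 5-{[(2E)-3,7-dimethylocta-2,6-dien-1-yl]sulfonyl}-1-phenyl-1H-tetrazole | CC(C)=CCC/C(C)=C/CS(=O)(=O)c1nnnn1-c1ccccc1
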